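# Proposed total synthesis of Pestalone D by benzannulation of a phthalide ynol ether

## Analysis of the target

Pestalone D (27) is a benzophenone in which ring A and ring B are joined only through one ketone carbon; it has no stereocentre, and the prenyl double bond carries two identical methyl groups, so no stereochemical control is needed. Ring A is hexasubstituted (C1 OMe, C2 Br, C3 Me, C4 Br, C5 OH, C6 ketone) and ring B is pentasubstituted (C1' ketone, C2' CHO, C3' OH, C4' H, C5' OH, C6' prenyl). The ketone carbon is flanked by four ortho substituents (C1–OMe and C5–OH on ring A, C2'–CHO and C6'–prenyl on ring B), so a late aryl–carbonyl bond formation would have to be forced at a very crowded centre. The ortho-formyl diaryl ketone is the most delicate unit: base or nucleophiles can trigger an intramolecular hydride shift that turns it into a 3-arylphthalide, and acid can close rings onto the aldehyde, the ketone or the prenyl group. The prenyl alkene is sensitive to electrophilic bromine, acid and radical halogenation, the three phenols to strong oxidants, and the two aryl bromides to metalation and low-valent metals. The two neighbouring benzylic carbons on ring B must also end at different oxidation levels (ketone at C1', aldehyde at C2'). The strategy rests on ring A: stripped of its bromines it is a 3-methoxy-5-methylphenol that carries the ketone carbon at C6, between the C5 hydroxyl and the C1 methoxy group, which is what a methyl-substituted vinylketene and a methoxyalkyne assemble, and C4 and C2 are then ortho and para to the new C5 hydroxyl, where bromine goes without further direction.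

## Retrosynthetic reasoning

The C2' aldehyde of 27 is formed last, from the benzylic alcohol of keto alcohol 26. The keto aldehyde is the form most exposed to base-induced rearrangement, so it should come from a neutral, heterogeneous oxidation and not be carried further. With the ketone already present, the only cyclic tautomer of 26 is a hemiketal at the ketone carbon, which has no C–H to oxidise, so the oxidation cannot run on to a lactone.

The ketone of 26 is traced back through silylated ketone 25 to the secondary alcohol of 24. The two benzylic carbons must be oxidised in this order. If the primary alcohol were oxidised while the secondary hydroxyl is free, the hydroxy aldehyde would close to a lactol and be oxidised back to a phthalide. In 24 the three phenols and the primary alcohol are silylated and only the secondary carbinol is free. No selective reagent is needed for this, because the carbinol sits between four ortho substituents and is the one hydroxyl a bulky silyl chloride cannot reach. Fluoride then uncovers all four hydroxyls of 25 at once.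

Silyl ether 24 comes from pentaol 23, and 23 from lactone 22 by one exhaustive hydride reduction that opens the lactone to the diol and removes both pivalates. The lactone is thus a storage form: it holds the future ketone carbon at the alcohol level and the future aldehyde carbon at the acid level until the aromatic chemistry is finished.

The two C–Br bonds of 22 are cut next, giving phenol 21. C4 is ortho and C2 para to the free C5 hydroxyl, and both are also activated by the C1 methoxy group. Ring B is deactivated by two pivalates and the lactone carbonyl, so electrophilic bromination should touch ring A only. Bromine is introduced after ring A is built because the annulation delivers the unhalogenated phenol directly.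

Ring A of 21 is disconnected at C5–C6, C1–C2 and C4–C5 into cyclobutenone 16 and ynol ether 11. C5, C4, C3 (with its methyl) and C2 come from 16; C6 and C1 (with its methoxy group) are the two alkyne carbons of 11. This cut is preferred over any cut at the ketone carbon: the bond from that carbon to ring B already exists in 11 as the phthalide C–C bond, and the bond to ring A is the bond from that carbon to the alkyne. No aryl–carbonyl coupling at the tetra-ortho-substituted centre is needed. The forward reaction must join the ketene carbonyl carbon to the alkyne carbon remote from oxygen, so that the ring B carbon ends between hydroxyl and methoxy; the polarisation of the ynol ether ensures this.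

Ynol ether 11 is cut at the bond between the phthalide carbon and the alkyne, and at the lactone C–O bond, giving aldehyde ester 7 and acetylide 9, which is generated from acetal 8. Addition to an aldehyde is the most dependable way to make this bond, and the ortho methyl ester closes the lactone as soon as alkoxide 10 has formed, so one operation gives the whole precursor.

The prenyl group of 7 is cut at the aryl–CH2 bond to bromide 5 and stannane 6. Direct C-prenylation of a resorcylate would go mainly between the two oxygens, which is the wrong position. The side chain must also come after the benzylic oxidation, which it would not survive. A cross-coupling at a halogen placed early solves both problems and tolerates the aldehyde.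

Aldehyde 5 goes back through benzylic bromide 4 and bis-pivalate 3 to bromophenol 2 and methyl orsellinate 1. Compound 1 supplies the ring B carbons, the ester carbon (future aldehyde carbon) and the methyl carbon (future ketone carbon). The forward steps must place bromine next to the methyl group, cap the phenols, and raise the methyl group to the aldehyde level by radical bromination and a neutral oxidation.

Cyclobutenone 16 is cut across the ring into propyne 12 and dichloroketene 14, generated from acid chloride 13; the [2+2] adduct 15 only has to lose its two chlorines.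

## Alternatives that were turned down

Alternative 1: The ketone is disconnected on both sides (C6–C(O) and C1'–C(O)) and its carbon is supplied as a one-carbon carbonyl unit in a carbonylative cross-coupling.

In the forward direction ring A enters as an aryl iodide and ring B as an arylboronate, tied beforehand through an ester between the C5 oxygen and the C2' carboxyl carbon, as in 4,6-dibromo-2-iodo-3-methoxy-5-methylphenyl 4,6-bis(methoxymethoxy)-3-(3-methylbut-2-enyl)-2-(4,4,5,5-tetramethyl-1,3,2-dioxaborolan-2-yl)benzoate (A2). Zerovalent palladium would add oxidatively to the C6–I bond of A2 and take up the carbonyl unit. The aroylpalladium would then be intercepted by the C1' boronate of the same molecule, which closes the seven-membered keto lactone 2,4-dibromo-1-methoxy-7,9-bis(methoxymethoxy)-3-methyl-10-(3-methylbut-2-enyl)dibenzo[b,e]oxepine-6,11-dione (A1).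

In its favour, both halves are made separately and joined late, and the tether turns a hopeless intermolecular coupling into a ring closure. Bromines and prenyl group are in place before the rings meet, so no bromination beside the alkene is needed.

Against it, A2 carries three carbon–halogen bonds on one ring and the palladium must choose the iodide, itself flanked by two ortho substituents. The acylpalladium derived from A2 must transmetalate with a boronate that has two ortho neighbours. Direct coupling without carbonyl insertion would give the six-membered lactone instead, and the crowded boronate of A2 is prone to protodeboronation. After A1, the aryl ester must be taken to the aldehyde beside an intact ketone, which again means over-reduction and ordered re-oxidation. The acetal protecting groups of A1 must also be removed with acid in the presence of the prenyl group and the keto aldehyde.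

In comparison, this plan is stronger on convergence and on having the halogens set early. The chosen strategy offers in exchange a bond to the ketone carbon made by plain aldehyde addition, no competition among three halogens at a metal, and regiochemistry fixed by the polarity of 11 and not by catalyst selectivity.

Alternative 2: Ring B is disconnected at C6'–C1' and C2'–C3' into a four-carbon diene and an alkynoate that already carries ring A.

In the forward direction the electron-rich diene 1-methoxy-7-methyl-1,3-bis(trimethylsilyloxy)octa-1,3,6-triene (A4) would undergo a Diels–Alder reaction with the triple bond of racemic methyl 4-(tert-butyldimethylsilyloxy)-4-[3,5-dibromo-2-methoxy-6-(methoxymethoxy)-4-methylphenyl]but-2-ynoate (A5). The nucleophilic, prenyl-substituted end of A4 would join the alkyne carbon of A5 that carries the ring A carbinol, and the ketene acetal carbon of A4 would join the carbon next to the ester. The adduct would aromatise by elimination to racemic methyl 2-[(tert-butyldimethylsilyloxy)(3,5-dibromo-2-methoxy-6-(methoxymethoxy)-4-methylphenyl)methyl]-4,6-dihydroxy-3-(3-methylbut-2-enyl)benzoate (A3).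

In its favour, the oxygen pattern of ring B, its ester and its prenyl group arise in one step with both phenols free. The polarity of A4 and A5 is matched, and ring A is complete with both bromines from the start.

Against it, the new C6'–C1' bond joins the substituted terminus of A4 to the alkyne carbon of A5 that bears a very bulky branched substituent. The cycloaddition would therefore need forcing conditions, under which a bis-silyl diene such as A4 tends to lose or transfer its silyl groups. Alkynoate A5 is itself a propargylic silyl ether flanked by two ortho substituents and would need several steps from a ring A aldehyde. After A3, the carbinol must be unmasked and oxidised and the ester reduced to the aldehyde. A free carbinol ortho to the ester would lactonise to the same kind of phthalide that the chosen route uses on purpose, so the end game is no shorter, and an acid-labile acetal still has to be removed.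

In comparison, this plan is stronger in avoiding a chemoselective late bromination and in needing no protection of the ring B phenols. The chosen strategy builds the less crowded ring (ring A still has two hydrogens when it is formed) from a small, unhindered vinylketene under neutral thermal conditions.

Alternative 3: Ring B is disconnected at C1'–C2' only and is grown from an open polycarbonyl chain by an aldol aromatisation modelled on polyketide biosynthesis.

In the forward direction an amine base would enolise racemic 6-[5-(3,5-dibromo-2-methoxy-6-(methoxymethoxy)-4-methylphenyl)-3-(3-methylbut-2-enyl)-2,4,5-trioxopentyl]-2,2-dimethyl-4H-1,3-dioxin-4-one (A7). The alpha carbon of the dioxinone (future C2') would add to the diketone carbonyl that lies further from ring A (future C1'). Loss of water would give 5-[3,5-dibromo-2-methoxy-6-(methoxymethoxy)-4-methylbenzoyl]-7-hydroxy-2,2-dimethyl-6-(3-methylbut-2-enyl)-4H-benzo[d][1,3]dioxin-4-one (A6).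

In its favour, the diaryl ketone is at its final oxidation level from the outset, so no crowded carbinol has to be oxidised. The C2' carbon and the C3' oxygen emerge masked together, and ring A is again complete.

Against it, A7 combines a 1,2-dione with an enolisable 1,3-dicarbonyl chain and a heat-sensitive dioxinone. Several enolisation and O-cyclisation modes compete, the dione can hydrate or rearrange under base, and assembling A7 requires acylation with a hindered aroyl-glyoxyl unit. After A6, the dioxinone carbonyl must be reduced to the aldehyde level beside a ketone, which brings back reduction and ordered re-oxidation, plus an acidic deprotection.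

In comparison, this plan is stronger on redox economy at the ketone. The chosen strategy is stronger on access to its precursor (six routine steps to 11) and on the predictability of the ring-forming event, a pericyclic cascade whose regiochemistry has a single polar bias.

Key step: step 9

Remark on the chemistry: 27 has no stereocentre. The one stereocentre carried from 10 to 24 (the phthalide and later carbinol carbon) is racemic throughout and is erased in step 13.

## Route

Step 1
Reactants: 1 methyl orsellinate (methyl 2,4-dihydroxy-6-methylbenzoate)
Product: 2 methyl 3-bromo-4,6-dihydroxy-2-methylbenzoate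
Conditions: NBS (1.0 equiv), MeCN, −30 → 0 °C
Reagents that add atoms: N-bromosuccinimide, O=C1CCC(=O)N1Br
Why: Electrophilic aromatic bromination; as is usual for 2,4-dihydroxybenzoates, the position para to the ester-chelated hydroxyl and ortho to the other hydroxyl (next to the methyl group) should be attacked in preference to the position between the two hydroxyls, and one equivalent at low temperature limits dibromination.

Step 2
Reactants: 2 methyl 3-bromo-4,6-dihydroxy-2-methylbenzoate
Product: 3 methyl 3-bromo-2-methyl-4,6-bis(pivaloyloxy)benzoate
Conditions: PivCl, Et3N, DMAP (cat.), CH2Cl2, 0 °C → rt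
Reagents that add atoms: pivaloyl chloride, CC(C)(C)C(Cl)=O
Why: DMAP-catalysed O-acylation of both phenols; the pivalates should survive the radical and palladium steps, deactivate ring B toward the later bromination, and be removed by hydride together with the lactone.

Step 3
Reactants: 3 methyl 3-bromo-2-methyl-4,6-bis(pivaloyloxy)benzoate
Product: 4 methyl 3-bromo-2-(bromomethyl)-4,6-bis(pivaloyloxy)benzoate
Conditions: NBS (1.05 equiv), AIBN (cat.), PhCF3, 80 °C
Reagents that add atoms: N-bromosuccinimide, O=C1CCC(=O)N1Br
Why: Wohl–Ziegler benzylic bromination; the ring is deactivated by two acyloxy groups, an ester and a bromine, so the radical chain should attack only the benzylic methyl group, and the step is placed before the prenyl group exists because an allylic side chain would not survive it.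

Step 4
Reactants: 4 methyl 3-bromo-2-(bromomethyl)-4,6-bis(pivaloyloxy)benzoate
Product: 5 methyl 3-bromo-2-formyl-4,6-bis(pivaloyloxy)benzoate
Conditions: NMO (excess), MeCN, rt
Reagents that add atoms: N-methylmorpholine N-oxide, C[N+]1([O-])CCOCC1
Why: Amine N-oxide oxidation of a benzylic bromide (O-alkylation of the N-oxide, then elimination of N-methylmorpholine), a neutral Kornblum-type oxidation that should leave the methyl ester and the pivalates untouched.

Step 5
Reactants: 5 methyl 3-bromo-2-formyl-4,6-bis(pivaloyloxy)benzoate; 6 tributyl(3-methylbut-2-enyl)stannane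
Product: 7 methyl 2-formyl-3-(3-methylbut-2-enyl)-4,6-bis(pivaloyloxy)benzoate
Conditions: Pd(PPh3)4 (cat.), DMF, 80 °C
Reagents that add atoms: none
Why: Stille coupling; oxidative addition of zerovalent palladium into the C–Br bond is helped by the ortho formyl group, and the allylpalladium intermediate should reductively eliminate at its unhindered CH2 terminus to give the linear prenyl arene; aldehyde, ester and pivalates are inert to the neutral stannane.

Step 6
Reactants: 7 methyl 2-formyl-3-(3-methylbut-2-enyl)-4,6-bis(pivaloyloxy)benzoate; 8 chloroacetaldehyde dimethyl acetal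
Product: 11 racemic 3-(methoxyethynyl)-4-(3-methylbut-2-enyl)-5,7-bis(pivaloyloxy)isobenzofuran-1(3H)-one, via lithium methoxyacetylide 9 (not isolated), via lithium alkoxide 10 (not isolated)
Conditions: 8, LiNEt2 (from n-BuLi/Et2NH, 3 equiv per 8), THF, 0 °C; then 7, −78 → −40 °C; aq. NH4Cl
Reagents that add atoms: none
Why: Double elimination and deprotonation of 8 by LiNEt2 gives acetylide 9, which should add to the aldehyde of 7 at −78 °C, where aryl pivalates and the hindered benzoate are not attacked; alkoxide 10 then closes the five-membered lactone on the neighbouring methyl ester (5-exo-trig acyl substitution); the new stereocentre forms without control, so 11 is racemic, which is of no consequence.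

Step 7
Reactants: 12 propyne; 13 trichloroacetyl chloride
Product: 15 4,4-dichloro-3-methylcyclobut-2-en-1-one, via dichloroketene 14 (not isolated)
Conditions: Zn–Cu couple, Et2O–DME, 0 °C → rt, dry-ice condenser
Reagents that add atoms: none
Why: Zinc removes two chlorines from 13 to give dichloroketene 14, which undergoes thermal [2+2] cycloaddition with the alkyne, its carbonyl carbon bonding to the terminal alkyne carbon so that the methyl group ends at C3 of the cyclobutenone.

Step 8
Reactants: 15 4,4-dichloro-3-methylcyclobut-2-en-1-one
Product: 16 3-methylcyclobut-2-en-1-one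
Conditions: Zn, AcOH, TMEDA, EtOH, 0 °C → rt
Reagents that add atoms: none
Why: Zinc–acetic acid reductive dechlorination alpha to the ketone via zinc enolates, a standard route to 3-alkylcyclobutenones; TMEDA buffers the medium so that the strained enone should not be over-reduced; the volatile product is used as a solution.

Step 9
Reactants: 11 racemic 3-(methoxyethynyl)-4-(3-methylbut-2-enyl)-5,7-bis(pivaloyloxy)isobenzofuran-1(3H)-one; 16 3-methylcyclobut-2-en-1-one
Product: 21 racemic 3-(2-hydroxy-6-methoxy-4-methylphenyl)-4-(3-methylbut-2-enyl)-5,7-bis(pivaloyloxy)isobenzofuran-1(3H)-one, via vinylketene 17 (not isolated), via vinylcyclobutenone adduct 18 (not isolated), via dienylketene 19 (not isolated), via cyclohexadienone 20 (not isolated)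
Conditions: 16 (1.3 equiv, two portions), toluene, 80 → 110 °C, sealed tube
Reagents that add atoms: none
Why: Danheiser benzannulation, the cyclobutenone–alkyne aromatic annulation long used with alkoxyalkynes to make resorcinol monoethers. Heating opens 16 by four-electron electrocyclic ring opening to vinylketene 17; its carbonyl carbon (future C5) bonds to the nucleophilic alkyne carbon of 11 remote from oxygen (future C6) and its alpha carbon (future C2) to the methoxy-bearing carbon (future C1) in a [2+2] cycloaddition that gives 18. Four-electron opening of 18 gives dienylketene 19, and ring A closes by six-electron electrocyclisation of the ketene carbon onto the terminal CH2 (C4–C5) to cyclohexadienone 20, which tautomerises to phenol 21; the C4–C5 bond is the cyclobutenone's own sigma bond, broken in the first opening and remade here. The single ring is thus closed by a pericyclic 6π process and not by an ionic cyclisation, so it does not depend on nucleophile–electrophile matching at the crowded carbon. No new stereocentre appears in 21: the stereocentres of 18 are lost on ring opening and the phthalide carbon is carried unchanged as a racemate. The selectivity needed is regiochemical, the ring B carbon must end between the new hydroxyl and the methoxy group, and it is secured by the polarisation of the ynol ether, whose oxygen lone pair makes the remote carbon the nucleophile toward the ketene carbonyl carbon. A methyl ynol ether is used because it has no beta hydrogen for a retro-ene fragmentation at these temperatures; pivalates, lactone and prenyl alkene are inert to the neutral thermal conditions, and 16 is kept near stoichiometric so that surplus vinylketene does not acylate the new phenol.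

Step 10
Reactants: 21 racemic 3-(2-hydroxy-6-methoxy-4-methylphenyl)-4-(3-methylbut-2-enyl)-5,7-bis(pivaloyloxy)isobenzofuran-1(3H)-one
Product: 22 racemic 3-(3,5-dibromo-2-hydroxy-6-methoxy-4-methylphenyl)-4-(3-methylbut-2-enyl)-5,7-bis(pivaloyloxy)isobenzofuran-1(3H)-one
Conditions: NBS (2.05 equiv), CH2Cl2, −78 → 0 °C, dark
Reagents that add atoms: N-bromosuccinimide, O=C1CCC(=O)N1Br
Why: Electrophilic aromatic bromination; C4 (ortho to C5–OH, para to C1–OMe) and C2 (para to C5–OH, ortho to C1–OMe) are the only doubly activated positions, ring B is switched off by its pivalates and the lactone carbonyl, and NBS in a dry non-nucleophilic solvent should react with the phenol much faster than with the trisubstituted alkene, without releasing HBr.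

Step 11
Reactants: 22 racemic 3-(3,5-dibromo-2-hydroxy-6-methoxy-4-methylphenyl)-4-(3-methylbut-2-enyl)-5,7-bis(pivaloyloxy)isobenzofuran-1(3H)-one
Product: 23 racemic 5-[(3,5-dibromo-2-hydroxy-6-methoxy-4-methylphenyl)(hydroxy)methyl]-4-(hydroxymethyl)-6-(3-methylbut-2-enyl)benzene-1,3-diol
Conditions: i-Bu2AlH (10 equiv), CH2Cl2, −78 → 0 °C; aq. potassium sodium tartrate
Reagents that add atoms: none
Why: Hydride reduction of the lactone to the diol and reductive cleavage of both aryl pivalates in one operation; aryl bromides and the alkene are inert to i-Bu2AlH, and the neutral tartrate work-up avoids acid-induced ionisation of the electron-rich benzylic alcohols; 23 is used crude.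

Step 12
Reactants: 23 racemic 5-[(3,5-dibromo-2-hydroxy-6-methoxy-4-methylphenyl)(hydroxy)methyl]-4-(hydroxymethyl)-6-(3-methylbut-2-enyl)benzene-1,3-diol
Product: 24 racemic [3,5-dibromo-2-(tert-butyldimethylsilyloxy)-6-methoxy-4-methylphenyl]{3,5-bis(tert-butyldimethylsilyloxy)-2-[(tert-butyldimethylsilyloxy)methyl]-6-(3-methylbut-2-enyl)phenyl}methanol
Conditions: TBSCl (6 equiv), imidazole, DMF, rt
Reagents that add atoms: tert-butyldimethylsilyl chloride, CC(C)(C)[Si](C)(C)Cl
Why: Silylation of the three phenols and the primary alcohol; the secondary carbinol, flanked by four ortho substituents, is too hindered for TBSCl–imidazole and should stay free, which differentiates the two benzylic carbons by sterics alone.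

Step 13
Reactants: 24 racemic [3,5-dibromo-2-(tert-butyldimethylsilyloxy)-6-methoxy-4-methylphenyl]{3,5-bis(tert-butyldimethylsilyloxy)-2-[(tert-butyldimethylsilyloxy)methyl]-6-(3-methylbut-2-enyl)phenyl}methanol
Product: 25 [3,5-dibromo-2-(tert-butyldimethylsilyloxy)-6-methoxy-4-methylphenyl]{3,5-bis(tert-butyldimethylsilyloxy)-2-[(tert-butyldimethylsilyloxy)methyl]-6-(3-methylbut-2-enyl)phenyl}methanone
Conditions: Dess–Martin periodinane, CH2Cl2, rt
Reagents that add atoms: none
Why: Dess–Martin oxidation of the secondary benzylic alcohol to the diaryl ketone; the compact hypervalent iodine reagent copes with hindered alcohols, and because the primary alcohol is silylated no lactol can form and be over-oxidised to a lactone; the stereocentre is removed here.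

Step 14
Reactants: 25 [3,5-dibromo-2-(tert-butyldimethylsilyloxy)-6-methoxy-4-methylphenyl]{3,5-bis(tert-butyldimethylsilyloxy)-2-[(tert-butyldimethylsilyloxy)methyl]-6-(3-methylbut-2-enyl)phenyl}methanone
Product: 26 (3,5-dibromo-2-hydroxy-6-methoxy-4-methylphenyl)[3,5-dihydroxy-2-(hydroxymethyl)-6-(3-methylbut-2-enyl)phenyl]methanone
Conditions: TBAF, AcOH (1:1, 5 equiv), THF, 0 °C → rt
Reagents that add atoms: none
Why: Fluoride-induced cleavage of all four silyl ethers; acetic acid buffers the phenoxides, and since no aldehyde is present yet, no base-induced hydride shift to a phthalide is possible at this stage.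

Step 15
Reactants: 26 (3,5-dibromo-2-hydroxy-6-methoxy-4-methylphenyl)[3,5-dihydroxy-2-(hydroxymethyl)-6-(3-methylbut-2-enyl)phenyl]methanone
Product: 27 Pestalone D, 2-(3,5-dibromo-2-hydroxy-6-methoxy-4-methylbenzoyl)-4,6-dihydroxy-3-(3-methylbut-2-enyl)benzaldehyde
Conditions: MnO2 (activated, excess), CH2Cl2, rt
Reagents that add atoms: none
Why: MnO2 oxidation of a benzylic, salicyl-type alcohol to the aldehyde under neutral heterogeneous conditions; the ketone is already in place, so the only ring tautomer of 26 is a hemiketal without an oxidisable C–H and the oxidation should stop at the keto aldehyde; phenols, alkene and aryl bromides are tolerated, and no base is present that could rearrange the product.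

## Compound list

1 | methyl orsellinate (methyl 2,4-dihydroxy-6-methylbenzoate) | COC(=O)c1c(C)cc(O)cc1O | starting material
2 | methyl 3-bromo-4,6-dihydroxy-2-methylbenzoate | COC(=O)c1c(C)c(Br)c(O)cc1O | intermediate
3 | methyl 3-bromo-2-methyl-4,6-bis(pivaloyloxy)benzoate | COC(=O)c1c(C)c(Br)c(OC(=O)C(C)(C)C)cc1OC(=O)C(C)(C)C | intermediate
4 | methyl 3-bromo-2-(bromomethyl)-4,6-bis(pivaloyloxy)benzoate | COC(=O)c1c(CBr)c(Br)c(OC(=O)C(C)(C)C)cc1OC(=O)C(C)(C)C | intermediate
5 | methyl 3-bromo-2-formyl-4,6-bis(pivaloyloxy)benzoate | COC(=O)c1c(C=O)c(Br)c(OC(=O)C(C)(C)C)cc1OC(=O)C(C)(C)C | intermediate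
6 | tributyl(3-methylbut-2-enyl)stannane | CC(C)=CC[Sn](CCCC)(CCCC)CCCC | starting material
7 | methyl 2-formyl-3-(3-methylbut-2-enyl)-4,6-bis(pivaloyloxy)benzoate | COC(=O)c1c(C=O)c(CC=C(C)C)c(OC(=O)C(C)(C)C)cc1OC(=O)C(C)(C)C | intermediate
8 | chloroacetaldehyde dimethyl acetal (2-chloro-1,1-dimethoxyethane) | COC(CCl)OC | starting material
9 | lithium methoxyacetylide | [Li]C#COC | intermediate
10 | racemic lithium alkoxide of methyl 2-(1-hydroxy-3-methoxyprop-2-ynyl)-3-(3-methylbut-2-enyl)-4,6-bis(pivaloyloxy)benzoate | COC#CC(O[Li])c1c(CC=C(C)C)c(OC(=O)C(C)(C)C)cc(OC(=O)C(C)(C)C)c1C(=O)OC | intermediate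
11 | racemic 3-(methoxyethynyl)-4-(3-methylbut-2-enyl)-5,7-bis(pivaloyloxy)isobenzofuran-1(3H)-one | COC#CC1OC(=O)c2c(OC(=O)C(C)(C)C)cc(OC(=O)C(C)(C)C)c(CC=C(C)C)c12 | intermediate
12 | propyne | CC#C | starting material
13 | trichloroacetyl chloride | ClC(Cl)(Cl)C(Cl)=O | starting material
14 | dichloroketene | ClC(Cl)=C=O | intermediate
15 | 4,4-dichloro-3-methylcyclobut-2-en-1-one | CC1=CC(=O)C1(Cl)Cl | intermediate
16 | 3-methylcyclobut-2-en-1-one | CC1=CC(=O)C1 | intermediate
17 | vinylketene, 3-methylbuta-1,3-dien-1-one | C=C(C)C=C=O | intermediate
18 | 3-[2-methoxy-4-oxo-3-(prop-1-en-2-yl)cyclobut-1-en-1-yl]-4-(3-methylbut-2-enyl)-5,7-bis(pivaloyloxy)isobenzofuran-1(3H)-one, racemic mixture of diastereomers | COC1=C(C2OC(=O)c3c(OC(=O)C(C)(C)C)cc(OC(=O)C(C)(C)C)c(CC=C(C)C)c23)C(=O)C1C(C)=C | intermediate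
19 | racemic 3-[(3E)-3-methoxy-5-methyl-1-oxohexa-1,3,5-trien-2-yl]-4-(3-methylbut-2-enyl)-5,7-bis(pivaloyloxy)isobenzofuran-1(3H)-one (ketene and isopropenyl groups cis) | O=C=C(C1OC(=O)c2c(OC(=O)C(C)(C)C)cc(OC(=O)C(C)(C)C)c(CC=C(C)C)c12)/C(OC)=C\C(C)=C | intermediate
20 | racemic 3-(2-methoxy-4-methyl-6-oxocyclohexa-1,3-dien-1-yl)-4-(3-methylbut-2-enyl)-5,7-bis(pivaloyloxy)isobenzofuran-1(3H)-one | COC1=C(C2OC(=O)c3c(OC(=O)C(C)(C)C)cc(OC(=O)C(C)(C)C)c(CC=C(C)C)c23)C(=O)CC(C)=C1 | intermediate
21 | racemic 3-(2-hydroxy-6-methoxy-4-methylphenyl)-4-(3-methylbut-2-enyl)-5,7-bis(pivaloyloxy)isobenzofuran-1(3H)-one | Cc1cc(O)c(C2OC(=O)c3c(OC(=O)C(C)(C)C)cc(OC(=O)C(C)(C)C)c(CC=C(C)C)c23)c(OC)c1 | intermediate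
22 | racemic 3-(3,5-dibromo-2-hydroxy-6-methoxy-4-methylphenyl)-4-(3-methylbut-2-enyl)-5,7-bis(pivaloyloxy)isobenzofuran-1(3H)-one | Cc1c(Br)c(O)c(C2OC(=O)c3c(OC(=O)C(C)(C)C)cc(OC(=O)C(C)(C)C)c(CC=C(C)C)c23)c(OC)c1Br | intermediate
23 | racemic 5-[(3,5-dibromo-2-hydroxy-6-methoxy-4-methylphenyl)(hydroxy)methyl]-4-(hydroxymethyl)-6-(3-methylbut-2-enyl)benzene-1,3-diol | COc1c(Br)c(C)c(Br)c(O)c1C(O)c1c(CO)c(O)cc(O)c1CC=C(C)C | intermediate
24 | racemic [3,5-dibromo-2-(tert-butyldimethylsilyloxy)-6-methoxy-4-methylphenyl]{3,5-bis(tert-butyldimethylsilyloxy)-2-[(tert-butyldimethylsilyloxy)methyl]-6-(3-methylbut-2-enyl)phenyl}methanol | COc1c(Br)c(C)c(Br)c(O[Si](C)(C)C(C)(C)C)c1C(O)c1c(CO[Si](C)(C)C(C)(C)C)c(O[Si](C)(C)C(C)(C)C)cc(O[Si](C)(C)C(C)(C)C)c1CC=C(C)C | intermediate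
25 | [3,5-dibromo-2-(tert-butyldimethylsilyloxy)-6-methoxy-4-methylphenyl]{3,5-bis(tert-butyldimethylsilyloxy)-2-[(tert-butyldimethylsilyloxy)methyl]-6-(3-methylbut-2-enyl)phenyl}methanone | COc1c(Br)c(C)c(Br)c(O[Si](C)(C)C(C)(C)C)c1C(=O)c1c(CO[Si](C)(C)C(C)(C)C)c(O[Si](C)(C)C(C)(C)C)cc(O[Si](C)(C)C(C)(C)C)c1CC=C(C)C | intermediate
26 | (3,5-dibromo-2-hydroxy-6-methoxy-4-methylphenyl)[3,5-dihydroxy-2-(hydroxymethyl)-6-(3-methylbut-2-enyl)phenyl]methanone | COc1c(Br)c(C)c(Br)c(O)c1C(=O)c1c(CO)c(O)cc(O)c1CC=C(C)C | intermediate
27 | Pestalone D, 2-(3,5-dibromo-2-hydroxy-6-methoxy-4-methylbenzoyl)-4,6-dihydroxy-3-(3-methylbut-2-enyl)benzaldehyde | COc1c(Br)c(C)c(Br)c(O)c1C(=O)c1c(C=O)c(O)cc(O)c1CC=C(C)C | target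

## Step count and least certain steps

Total step count: 15. Longest linear sequence: 13 steps (steps 1–6 and 9–15, from 1); the cyclobutenone branch (steps 7 and 8) joins at step 9.

**Step 9 (key step).** The capture of vinylketene 17 by the hindered ynol ether of 11, whose propargylic oxygen also lowers its nucleophilicity, may be slower than dimerisation of the ketene. Prolonged heating may ionise the propargylic lactone C–O bond, and surplus ketene may acylate the new phenol. Fallback, from 11 to 21: the same vinylketene is generated at room temperature by photochemical Wolff rearrangement of 1-diazo-3-methylbut-3-en-2-one F1. F1 is prepared from commercial 3-methylbut-3-en-2-one by detrifluoroacetylative diazo transfer (LiN(SiMe3)2, CF3CO2CH2CF3; then MsN3, Et3N). Irradiation of 11 with F1 in CH2Cl2 should give adduct 18 without heating, and brief warming then completes the opening and electrocyclisation through 19 and 20 to 21.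

**Step 6.** Lithium methoxide set free during formation of 9 and during lactonisation, or residual amide base, may cleave the aryl pivalates, and the ynol ether may hydrate on work-up. Fallback, from 7 to 11: acetylide 9 is made free of amine and alkoxide from (E)-1,2-dichloro-1-methoxyethene F2 (from trichloroethylene, methanol and KH) with two equivalents of n-BuLi at −78 °C. After addition to 7 the mixture is quenched cold with acetic acid to give racemic methyl 2-(1-hydroxy-3-methoxyprop-2-ynyl)-3-(3-methylbut-2-enyl)-4,6-bis(pivaloyloxy)benzoate F3. Gentle warming of F3 in toluene closes the lactone on the neutral alcohol, releasing methanol instead of methoxide, and gives 11.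

**Step 11.** With the ring A oxygen bound to aluminium, the benzylic C–O bond ortho to it may ionise and take up hydride (over-reduction to a diarylmethane). The pentaol may also cyclodehydrate on isolation, or self-condense through ionisation of its hydroxy-activated primary benzylic alcohol. Fallback, from 22 to 24: the ring A phenol is silylated first (TBSOTf, 2,6-lutidine) to racemic 3-[3,5-dibromo-2-(tert-butyldimethylsilyloxy)-6-methoxy-4-methylphenyl]-4-(3-methylbut-2-enyl)-5,7-bis(pivaloyloxy)isobenzofuran-1(3H)-one F4. Reduction with i-Bu2AlH then gives racemic 5-{[3,5-dibromo-2-(tert-butyldimethylsilyloxy)-6-methoxy-4-methylphenyl](hydroxy)methyl}-4-(hydroxymethyl)-6-(3-methylbut-2-enyl)benzene-1,3-diol F5, and TBSCl–imidazole converts F5 into 24.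

**Step 10.** The prenyl alkene may take up bromine, or the second bromination at C2 (between methoxy and methyl) may stall. Fallback, from 21 to 22: exhaustive bromination with pyridinium tribromide is accepted and gives 3-(3,5-dibromo-2-hydroxy-6-methoxy-4-methylphenyl)-4-(2,3-dibromo-3-methylbutyl)-5,7-bis(pivaloyloxy)isobenzofuran-1(3H)-one F6 as a diastereomer mixture. Zinc dust in acetic acid then removes only the vicinal dibromide by reductive anti-elimination and regenerates the alkene, giving 22.

**Step 5.** Transmetalation at the di-ortho-substituted arylpalladium may be slow, and allylic transposition may give some branched 1,1-dimethylallyl isomer. Fallback, from 5 to 7: Stille coupling with allyltributylstannane, which has no regiochemical issue, gives methyl 3-allyl-2-formyl-4,6-bis(pivaloyloxy)benzoate F7. Cross-metathesis of F7 with 2-methylbut-2-ene (second-generation Grubbs catalyst, RuCl2(=CHPh)(PCy3)(H2IMes)) then builds the prenyl group and gives 7.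

**Step 1.** Bromination may also occur between the two hydroxyls, or twice. Fallback, from 1 to 3: the non-chelated hydroxyl is acylated first (PivCl, 1 equiv, pyridine, 0 °C) to methyl 2-hydroxy-6-methyl-4-(pivaloyloxy)benzoate F8. Bromination with NBS is then directed para to the single remaining, ester-chelated hydroxyl and gives methyl 3-bromo-6-hydroxy-2-methyl-4-(pivaloyloxy)benzoate F9. A second pivaloylation (PivCl, Et3N, DMAP) gives 3.

## Further compounds

F1 | step 9 | 1-diazo-3-methylbut-3-en-2-one | C=C(C)C(=O)C=[N+]=[N-]
F2 | step 6 | (E)-1,2-dichloro-1-methoxyethene | CO/C(Cl)=C\Cl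
F3 | step 6 | racemic methyl 2-(1-hydroxy-3-methoxyprop-2-ynyl)-3-(3-methylbut-2-enyl)-4,6-bis(pivaloyloxy)benzoate | COC#CC(O)c1c(CC=C(C)C)c(OC(=O)C(C)(C)C)cc(OC(=O)C(C)(C)C)c1C(=O)OC
F4 | step 11 | racemic 3-[3,5-dibromo-2-(tert-butyldimethylsilyloxy)-6-methoxy-4-methylphenyl]-4-(3-methylbut-2-enyl)-5,7-bis(pivaloyloxy)isobenzofuran-1(3H)-one | Cc1c(Br)c(O[Si](C)(C)C(C)(C)C)c(C2OC(=O)c3c(OC(=O)C(C)(C)C)cc(OC(=O)C(C)(C)C)c(CC=C(C)C)c23)c(OC)c1Br
F5 | step 11 | racemic 5-{[3,5-dibromo-2-(tert-butyldimethylsilyloxy)-6-methoxy-4-methylphenyl](hydroxy)methyl}-4-(hydroxymethyl)-6-(3-methylbut-2-enyl)benzene-1,3-diol | COc1c(Br)c(C)c(Br)c(O[Si](C)(C)C(C)(C)C)c1C(O)c1c(CO)c(O)cc(O)c1CC=C(C)C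
F6 | step 10 | 3-(3,5-dibromo-2-hydroxy-6-methoxy-4-methylphenyl)-4-(2,3-dibromo-3-methylbutyl)-5,7-bis(pivaloyloxy)isobenzofuran-1(3H)-one, mixture of diastereomers | Cc1c(Br)c(O)c(C2OC(=O)c3c(OC(=O)C(C)(C)C)cc(OC(=O)C(C)(C)C)c(CC(Br)C(C)(C)Br)c23)c(OC)c1Br
F7 | step 5 | methyl 3-allyl-2-formyl-4,6-bis(pivaloyloxy)benzoate | COC(=O)c1c(C=O)c(CC=C)c(OC(=O)C(C)(C)C)cc1OC(=O)C(C)(C)C
F8 | step 1 | methyl 2-hydroxy-6-methyl-4-(pivaloyloxy)benzoate | COC(=O)c1c(C)cc(OC(=O)C(C)(C)C)cc1O
F9 | step 1 | methyl 3-bromo-6-hydroxy-2-methyl-4-(pivaloyloxy)benzoate | COC(=O)c1c(C)c(Br)c(OC(=O)C(C)(C)C)cc1O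
A1 | alternative 1 | 2,4-dibromo-1-methoxy-7,9-bis(methoxymethoxy)-3-methyl-10-(3-methylbut-2-enyl)dibenzo[b,e]oxepine-6,11-dione | O=C1Oc2c(Br)c(C)c(Br)c(OC)c2C(=O)c2c(CC=C(C)C)c(OCOC)cc(OCOC)c21
A2 | alternative 1 | 4,6-dibromo-2-iodo-3-methoxy-5-methylphenyl 4,6-bis(methoxymethoxy)-3-(3-methylbut-2-enyl)-2-(4,4,5,5-tetramethyl-1,3,2-dioxaborolan-2-yl)benzoate | COc1c(Br)c(C)c(Br)c(OC(=O)c2c(OCOC)cc(OCOC)c(CC=C(C)C)c2B2OC(C)(C)C(C)(C)O2)c1I
A3 | alternative 2 | racemic methyl 2-[(tert-butyldimethylsilyloxy)(3,5-dibromo-2-methoxy-6-(methoxymethoxy)-4-methylphenyl)methyl]-4,6-dihydroxy-3-(3-methylbut-2-enyl)benzoate | COC(=O)c1c(O)cc(O)c(CC=C(C)C)c1C(O[Si](C)(C)C(C)(C)C)c1c(OC)c(Br)c(C)c(Br)c1OCOC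
A4 | alternative 2 | 1-methoxy-7-methyl-1,3-bis(trimethylsilyloxy)octa-1,3,6-triene | COC(O[Si](C)(C)C)=CC(O[Si](C)(C)C)=CCC=C(C)C
A5 | alternative 2 | racemic methyl 4-(tert-butyldimethylsilyloxy)-4-[3,5-dibromo-2-methoxy-6-(methoxymethoxy)-4-methylphenyl]but-2-ynoate | COC(=O)C#CC(O[Si](C)(C)C(C)(C)C)c1c(OC)c(Br)c(C)c(Br)c1OCOC
A6 | alternative 3 | 5-[3,5-dibromo-2-methoxy-6-(methoxymethoxy)-4-methylbenzoyl]-7-hydroxy-2,2-dimethyl-6-(3-methylbut-2-enyl)-4H-benzo[d][1,3]dioxin-4-one | CC1(C)OC(=O)c2c(O1)cc(O)c(CC=C(C)C)c2C(=O)c1c(OC)c(Br)c(C)c(Br)c1OCOC
A7 | alternative 3 | racemic 6-[5-(3,5-dibromo-2-methoxy-6-(methoxymethoxy)-4-methylphenyl)-3-(3-methylbut-2-enyl)-2,4,5-trioxopentyl]-2,2-dimethyl-4H-1,3-dioxin-4-one | CC1(C)OC(=O)C=C(CC(=O)C(CC=C(C)C)C(=O)C(=O)c2c(OC)c(Br)c(C)c(Br)c2OCOC)O1
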